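**Retrosynthetic overview**
- Target ⇐ phenol unmasking, C8=C9 dehydrogenation, esterification of the C6 alcohol, and hydroxyl-directed reduction of a C6 ketone.
- Five-membered ring (formed last): C4–C5 bond by cation–π (Mukaiyama/Prins-type) addition of a ring silyl enol ether to the side-chain isopropyl ketone; the ketone stands in for the biosynthetic olefin so that C4–OH arrives directly.
- Seven-membered ring: 1,2-shift ring expansion of a six-membered tertiary allylic alcohol through an exocyclic tertiary cation; this step also creates the C1 quaternary stereocentre.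
- Six-membered ring is bought (5-methylcyclohexane-1,3-dione); the side chain comes from 3-methylbutan-2-one and 2,3-dibromopropene.
- Ring order: six (purchased) → seven → five.

Assumption: the biosynthesis is taken as farnesyl cation → six-membered (bisabolyl-type) tertiary cation → 1,2-shift ring expansion → five-ring closure onto the isopropyl-bearing carbon → late oxidation and vanilloylation; daucane numbering is used for the core (C1 quaternary, C4 carbinol, C5 ring-fusion CH, C6 ester carbon, C8=C9, C10 ketone).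

**Step 1**
Reactants: 1 3-methylbutan-2-one; 2 2,3-dibromoprop-1-ene
Product: 4 6-bromo-2-methylhept-6-en-3-one, via lithium enolate 3 (not isolated)
Conditions: LiN(iPr)2, THF, −78 °C; then 2, −78 → 0 °C
Reagents that add atoms: none
Why: kinetic enolate alkylation at the methyl group with the allylic bromide (the vinylic bromide is inert); no stereocentre is formed.

**Step 2**
Reactants: 5 5-methylcyclohexane-1,3-dione
Product: 6 5-methyl-3-[(triisopropylsilyl)oxy]cyclohex-2-en-1-one (racemic)
Conditions: triisopropylsilyl trifluoromethanesulfonate, Et3N, CH2Cl2, 0 °C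
Reagents that add atoms: triisopropylsilyl trifluoromethanesulfonate, CC(C)[Si](OS(=O)(=O)C(F)(F)F)(C(C)C)C(C)C
Why: O-silylation of a cyclic 1,3-dione gives the silyl vinylogous ester; its methyl-bearing stereocentre (future C8) is erased in step 8, so the racemate is used.

**Step 3**
Reactants: 4 6-bromo-2-methylhept-6-en-3-one; 6 5-methyl-3-[(triisopropylsilyl)oxy]cyclohex-2-en-1-one
Product: 9 6-{1-hydroxy-5-methyl-3-[(triisopropylsilyl)oxy]cyclohex-2-en-1-yl}-2-methylhept-6-en-3-one (stereoisomer mixture), via potassium enolate 7 (not isolated), via vinyllithium–enolate 8 (not isolated)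
Conditions: KH, THF, 0 °C; t-BuLi (2 equiv), −78 °C; then 6, −78 → −40 °C; aq NH4Cl (pH 8 work-up, no silica)
Reagents that add atoms: none
Why: the ketone is masked in situ as its enolate, bromine–lithium exchange gives the vinyllithium, and this adds 1,2 to the vinylogous ester (Stork–Danheiser-type addition); the carbinol stereocentre is destroyed in step 4.

**Step 4**
Reactants: 9 6-{1-hydroxy-5-methyl-3-[(triisopropylsilyl)oxy]cyclohex-2-en-1-yl}-2-methylhept-6-en-3-one
Product: 11 (2S)-2,6-dimethyl-2-(4-methyl-3-oxopentyl)-4-[(triisopropylsilyl)oxy]cyclohept-3-en-1-one (6RS), via tertiary carbocation 10 (not isolated)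
Conditions: [trans-N,N′-bis(3,5-di-tert-butylsalicylidene)-1,2-cyclohexanediaminato]cobalt (divalent cobalt, 5 mol %, enantiomer giving the 2S ketone), N-fluoro-2,4,6-trimethylpyridinium tetrafluoroborate (1.1 equiv), PhSiH3 (1.1 equiv), acetone, −20 °C
Reagents that add atoms: none
Why: Proposed new method: a cobalt hydride transfers a hydrogen atom to the terminal CH2 of the 1,1-disubstituted alkene and the tertiary radical is oxidised (radical–polar crossover) to a cation equivalent next to the carbinol; the electron-rich enol-ether vinyl carbon then migrates in preference to the ring CH2 (semipinacol 1,2-shift), giving the ring-expanded ketone with the enol ether intact, and the chiral salen ligand is asked to select the face of the prochiral cationic carbon to set the quaternary centre; the closest known reaction type is the cobalt–salen hydrogen-atom-transfer semipinacol rearrangement of tertiary allylic alcohols.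

**Step 5**
Reactants: 11 (2S)-2,6-dimethyl-2-(4-methyl-3-oxopentyl)-4-[(triisopropylsilyl)oxy]cyclohept-3-en-1-one
Product: 13 (3R,3aR,8aS)-3-hydroxy-6,8a-dimethyl-3-(propan-2-yl)octahydroazulene-4,8(1H,5H)-dione (6RS; trans-fused, OH cis to the angular methyl), via titanium aldolate 12 (not isolated)
Conditions: TiCl4 (1.2 equiv), CH2Cl2, −78 → −30 °C; aq NaHCO3
Reagents that add atoms: none
Why: intramolecular Mukaiyama (Prins-type) aldol of the regiodefined enol silane onto the Lewis-acid-activated isopropyl ketone closes the five-membered ring; the hindered tertiary titanium aldolate is expected to form reversibly on warming and settle in the chelated trans-fused isomer with isopropyl anti to the angular methyl, which sets C5 and C4.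

**Step 6**
Reactants: 13 (3R,3aR,8aS)-3-hydroxy-6,8a-dimethyl-3-(propan-2-yl)octahydroazulene-4,8(1H,5H)-dione
Product: 14 (3R,3aS,4S,8aS)-3,4-dihydroxy-6,8a-dimethyl-3-(propan-2-yl)octahydroazulen-8(1H)-one (6RS)
Conditions: Me4N[BH(OAc)3], MeCN/AcOH (1:1), −30 °C
Reagents that add atoms: none
Why: Evans–Saksena hydroxyl-directed reduction delivers hydride from the C4–O-bound boron to the same face of the C6 ketone, giving the anti-1,3-diol (C6 S); the hindered C10 ketone has no directing β-hydroxyl and is untouched.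

**Step 7**
Reactants: 14 (3R,3aS,4S,8aS)-3,4-dihydroxy-6,8a-dimethyl-3-(propan-2-yl)octahydroazulen-8(1H)-one; 15 4-acetoxy-3-methoxybenzoic acid
Product: 16 (3R,3aS,4S,8aS)-3-hydroxy-6,8a-dimethyl-8-oxo-3-(propan-2-yl)decahydroazulen-4-yl 4-acetoxy-3-methoxybenzoate (6RS)
Conditions: DCC, DMAP (cat.), CH2Cl2, 0 → 25 °C
Reagents that add atoms: none
Why: Steglich esterification acylates the secondary C6 alcohol only, because the tertiary C4 alcohol is too hindered; no stereocentre is touched.

**Step 8**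
Reactants: 16 (3R,3aS,4S,8aS)-3-hydroxy-6,8a-dimethyl-8-oxo-3-(propan-2-yl)decahydroazulen-4-yl 4-acetoxy-3-methoxybenzoate
Product: 17 (3R,3aS,4S,8aS)-3-hydroxy-6,8a-dimethyl-8-oxo-3-(propan-2-yl)-1,2,3,3a,4,5,8,8a-octahydroazulen-4-yl 4-acetoxy-3-methoxybenzoate
Conditions: IBX (1.5 equiv), 4-methoxypyridine N-oxide, DMSO, 25 °C
Reagents that add atoms: none
Why: IBX dehydrogenation of the ketone can only run toward C9 (C1 is quaternary), giving the C8=C9 enone and merging both C8 epimers into one compound.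

**Step 9**
Reactants: 17 (3R,3aS,4S,8aS)-3-hydroxy-6,8a-dimethyl-8-oxo-3-(propan-2-yl)-1,2,3,3a,4,5,8,8a-octahydroazulen-4-yl 4-acetoxy-3-methoxybenzoate
Product: 18 (3R,3aS,4S,8aS)-3-hydroxy-6,8a-dimethyl-8-oxo-3-(propan-2-yl)-1,2,3,3a,4,5,8,8a-octahydroazulen-4-yl 4-hydroxy-3-methoxybenzoate (CNP0136950.2)
Conditions: NH4OAc, MeOH/H2O (4:1), 25 °C
Reagents that add atoms: none
Why: near-neutral chemoselective cleavage of the aryl acetate leaves the hindered alkyl benzoate and the enone intact (no base-induced vinylogous elimination of the C6 ester).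

**Compound list**
1 | 3-methylbutan-2-one | CC(=O)C(C)C | starting material
2 | 2,3-dibromoprop-1-ene | C=C(Br)CBr | starting material
3 | lithium 3-methylbut-1-en-2-olate | C=C(O[Li])C(C)C | intermediate
4 | 6-bromo-2-methylhept-6-en-3-one | C=C(Br)CCC(=O)C(C)C | intermediate
5 | 5-methylcyclohexane-1,3-dione | CC1CC(=O)CC(=O)C1 | starting material
6 | 5-methyl-3-[(triisopropylsilyl)oxy]cyclohex-2-en-1-one (racemic) | CC1CC(=O)C=C(O[Si](C(C)C)(C(C)C)C(C)C)C1 | intermediate
7 | potassium 6-bromo-2-methylhepta-3,6-dien-3-olate (enolate regiochemistry immaterial) | C=C(Br)CC=C(O[K])C(C)C | intermediate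
8 | potassium 6-lithio-2-methylhepta-3,6-dien-3-olate | [Li]C(=C)CC=C(O[K])C(C)C | intermediate
9 | 6-{1-hydroxy-5-methyl-3-[(triisopropylsilyl)oxy]cyclohex-2-en-1-yl}-2-methylhept-6-en-3-one (stereoisomer mixture) | C=C(CCC(=O)C(C)C)C1(O)CC(C)CC(O[Si](C(C)C)(C(C)C)C(C)C)=C1 | intermediate
10 | 2-{1-hydroxy-5-methyl-3-[(triisopropylsilyl)oxy]cyclohex-2-en-1-yl}-6-methyl-5-oxoheptan-2-ylium | C[C+](CCC(=O)C(C)C)C1(O)CC(C)CC(O[Si](C(C)C)(C(C)C)C(C)C)=C1 | intermediate
11 | (2S)-2,6-dimethyl-2-(4-methyl-3-oxopentyl)-4-[(triisopropylsilyl)oxy]cyclohept-3-en-1-one (6RS) | CC(C)C(=O)CC[C@]1(C)C(=O)CC(C)CC(O[Si](C(C)C)(C(C)C)C(C)C)=C1 | intermediate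
12 | trichlorotitanium alkoxide (aldolate) of 13 | O=C1CC(C)CC(=O)[C@@]2(C)CC[C@@](O[Ti](Cl)(Cl)Cl)(C(C)C)[C@H]12 | intermediate
13 | (3R,3aR,8aS)-3-hydroxy-6,8a-dimethyl-3-(propan-2-yl)octahydroazulene-4,8(1H,5H)-dione (6RS) | O=C1CC(C)CC(=O)[C@@]2(C)CC[C@@](O)(C(C)C)[C@H]12 | intermediate
14 | (3R,3aS,4S,8aS)-3,4-dihydroxy-6,8a-dimethyl-3-(propan-2-yl)octahydroazulen-8(1H)-one (6RS) | O[C@H]1CC(C)CC(=O)[C@@]2(C)CC[C@@](O)(C(C)C)[C@H]12 | intermediate
15 | 4-acetoxy-3-methoxybenzoic acid | COc1cc(C(=O)O)ccc1OC(C)=O | starting material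
16 | (3R,3aS,4S,8aS)-3-hydroxy-6,8a-dimethyl-8-oxo-3-(propan-2-yl)decahydroazulen-4-yl 4-acetoxy-3-methoxybenzoate (6RS) | COc1cc(C(=O)O[C@H]2CC(C)CC(=O)[C@@]3(C)CC[C@@](O)(C(C)C)[C@H]23)ccc1OC(C)=O | intermediate
17 | (3R,3aS,4S,8aS)-3-hydroxy-6,8a-dimethyl-8-oxo-3-(propan-2-yl)-1,2,3,3a,4,5,8,8a-octahydroazulen-4-yl 4-acetoxy-3-methoxybenzoate | COc1cc(C(=O)O[C@H]2CC(C)=CC(=O)[C@@]3(C)CC[C@@](O)(C(C)C)[C@H]23)ccc1OC(C)=O | intermediate
18 | (3R,3aS,4S,8aS)-3-hydroxy-6,8a-dimethyl-8-oxo-3-(propan-2-yl)-1,2,3,3a,4,5,8,8a-octahydroazulen-4-yl 4-hydroxy-3-methoxybenzoate | COc1cc(C(=O)O[C@H]2CC(C)=CC(=O)[C@@]3(C)CC[C@@](O)(C(C)C)[C@H]23)ccc1O | target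

**Step count**
Total steps: 9. Longest linear sequence: 8 (steps 1, 3, 4, 5, 6, 7, 8, 9).

**Three steps most likely to fail**

Step 4 (ring expansion and absolute configuration). Risks are low enantioinduction on a substrate that is itself a stereoisomer mixture, fluorination of the enol ether by the N–F oxidant, and epoxide formation instead of migration. Fallback: setting out from 9, run the ring expansion with the achiral complex [N,N′-bis(3,5-di-tert-butylsalicylidene)-1,2-ethanediaminato]cobalt to give racemic ring-expanded ketone F4. Carry it through the conditions of steps 5 and 6 to racemic hydroxy diketone F5 and racemic diol F6. Esterify F6 with (S)-2-methoxy-2-phenylacetic acid (DCC, DMAP) and separate the two diastereomers, the wanted (S)-methoxyphenylacetate of 14 F7 and the unwanted (S)-methoxyphenylacetate of ent-14 F8, by chromatography or crystallisation. Saponify F7 (LiOH, aq THF) to come back to the route at 14.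

Step 5 (ring fusion and C4 configuration). Direct attack on the ring sp2 carbon next to the tether-bearing quaternary centre kinetically favours the cis-fused ketol, so the step depends on the aldolate equilibrating to the trans-fused chelate; dehydration to the ring-fusion enone is the competing sink. Fallback: setting out from 11, cleave the silyl enol ether (1 M HCl, THF, 0 °C) to (2S)-2,6-dimethyl-2-(4-methyl-3-oxopentyl)cycloheptane-1,4-dione F9. Close the ring under reversible, magnesium-templated aldol conditions (Mg(OMe)2, MeOH/THF, 0 °C), so that all ketol isomers interconvert by retro-aldol and the least strained chelate accumulates, coming back at 13.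

Step 3 (fragment union). The in situ enolate may self-condense or quench the vinyllithium, and the carbinol 9 is acid-labile. Fallback: setting out from 4, protect the ketone as 6-bromo-3,3-dimethoxy-2-methylhept-6-ene F1 (HC(OMe)3, MeOH, TsOH cat.). Exchange with t-BuLi and add to 6 to give the ketal carbinol 1-(5,5-dimethoxy-6-methylhept-1-en-2-yl)-5-methyl-3-[(triisopropylsilyl)oxy]cyclohex-2-en-1-ol F2. Ring-expand under the step 4 conditions to (2S)-2-(3,3-dimethoxy-4-methylpentyl)-2,6-dimethyl-4-[(triisopropylsilyl)oxy]cyclohept-3-en-1-one F3. Unmask the ketone (pyridinium p-toluenesulfonate, wet acetone, 0 °C; the hindered silyl enol ether should survive) to come back at 11.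

**Further compounds**
F1 | step 3 | 6-bromo-3,3-dimethoxy-2-methylhept-6-ene | C=C(Br)CCC(OC)(OC)C(C)C
F2 | step 3 | 1-(5,5-dimethoxy-6-methylhept-1-en-2-yl)-5-methyl-3-[(triisopropylsilyl)oxy]cyclohex-2-en-1-ol (stereoisomer mixture) | C=C(CCC(OC)(OC)C(C)C)C1(O)CC(C)CC(O[Si](C(C)C)(C(C)C)C(C)C)=C1
F3 | step 3 | (2S)-2-(3,3-dimethoxy-4-methylpentyl)-2,6-dimethyl-4-[(triisopropylsilyl)oxy]cyclohept-3-en-1-one (6RS) | CC(C)C(OC)(OC)CC[C@]1(C)C(=O)CC(C)CC(O[Si](C(C)C)(C(C)C)C(C)C)=C1
F4 | step 4 | racemic 2,6-dimethyl-2-(4-methyl-3-oxopentyl)-4-[(triisopropylsilyl)oxy]cyclohept-3-en-1-one (1:1 mixture of 11 and its enantiomer) | CC(C)C(=O)CC[C@]1(C)C(=O)CC(C)CC(O[Si](C(C)C)(C(C)C)C(C)C)=C1.CC(C)C(=O)CC[C@@]1(C)C(=O)CC(C)CC(O[Si](C(C)C)(C(C)C)C(C)C)=C1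
F5 | step 4 | racemic 3-hydroxy-6,8a-dimethyl-3-(propan-2-yl)octahydroazulene-4,8(1H,5H)-dione (1:1 mixture of 13 and its enantiomer) | O=C1CC(C)CC(=O)[C@@]2(C)CC[C@@](O)(C(C)C)[C@H]12.O=C1CC(C)CC(=O)[C@]2(C)CC[C@](O)(C(C)C)[C@@H]12
F6 | step 4 | racemic 3,4-dihydroxy-6,8a-dimethyl-3-(propan-2-yl)octahydroazulen-8(1H)-one (1:1 mixture of 14 and its enantiomer) | O[C@H]1CC(C)CC(=O)[C@@]2(C)CC[C@@](O)(C(C)C)[C@H]12.O[C@@H]1CC(C)CC(=O)[C@]2(C)CC[C@](O)(C(C)C)[C@@H]12
F7 | step 4 | (3R,3aS,4S,8aS)-3-hydroxy-6,8a-dimethyl-8-oxo-3-(propan-2-yl)decahydroazulen-4-yl (2S)-2-methoxy-2-phenylacetate | CO[C@H](C(=O)O[C@H]1CC(C)CC(=O)[C@@]2(C)CC[C@@](O)(C(C)C)[C@H]12)c1ccccc1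
F8 | step 4 | (3S,3aR,4R,8aR)-3-hydroxy-6,8a-dimethyl-8-oxo-3-(propan-2-yl)decahydroazulen-4-yl (2S)-2-methoxy-2-phenylacetate | CO[C@H](C(=O)O[C@@H]1CC(C)CC(=O)[C@]2(C)CC[C@](O)(C(C)C)[C@@H]12)c1ccccc1
F9 | step 5 | (2S)-2,6-dimethyl-2-(4-methyl-3-oxopentyl)cycloheptane-1,4-dione (6RS) | CC(C)C(=O)CC[C@]1(C)C(=O)CC(C)CC(=O)C1
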